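Readings and results are simulated on assumed constants, noise included.

**Slow or stopped.** Slowness is what I suspect first when a flask makes little product, so I look at whether the product is still rising. In the spring run the left-handed product reads 9.4% at 20.0 min and 9.3% at 120 min, which differ by less than the scatter of 0.3 percentage points. That run has stopped, and waiting does not look useful.

| setting | dusk | dawn | spring | flask |
|---|---|---|---|---|
| left-handed substrate | 0.050 M | 0.050 M | 0.050 M | 0.050 M |
| right-handed substrate | 0.050 M | 0.050 M | 0.050 M | 0.050 M |
| partner | 0.21 M | 0.33 M | 0.15 M | 0.150 M |
| precatalyst | 2.5 mM | 2.5 mM | 5 mM | 2.5 mM |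
| remark | run made earlier | run made earlier | run made earlier |  |
| time |  |  |  | 2.0 h |

- dusk (time / min: right-handed substrate / %, left-handed substrate / %, left-handed product / %): 10.0: 47.5, 45.6, 4.6; 20.0: 47.8, 45.3, 4.8; 50.0: 47.0, 45.1, 5.0; 120: 47.5, 44.8, 5.2
- dawn (time / min: right-handed substrate / %, left-handed substrate / %, left-handed product / %): 15.0: 47.2, 44.9, 4.8; 40.0: 47.4, 44.5, 4.8; 80.0: 47.0, 45.0, 4.5; 120: 47.7, 44.7, 5.0
- spring (time / min: right-handed substrate / %, left-handed substrate / %, left-handed product / %): 10.0: 45.0, 40.9, 8.2; 20.0: 44.9, 40.8, 9.4; 50.0: 45.0, 40.7, 9.6; 120: 45.2, 40.3, 9.3

(standard deviation of a reading: 0.3 percentage points)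

- free catalyst is single-handed; left-handed substrate and right-handed substrate are mirror images of each other, charged as a racemate, each of them at the stated concentration
- the analysis behind the earlier runs scatters by 0.3 percentage points, standard deviation

- whether the excess of right-handed substrate over left-handed substrate among what is left of the two reaches 99% by 2.0 h (yes / no)
- the highest excess of right-handed substrate over left-handed substrate among what is left of the two up to 2.0 h

**The nearest run.** The flask has the partner of the spring run but half its precatalyst. Which of these matters? From the dusk run to the dawn run, partner goes from 0.21 M to 0.33 M, yet the left-handed product at 120 min reads 5.2% and 5.0%, within the scatter. The spring run, with twice the precatalyst of the dusk run, reads twice that product. So I count turns per catalyst.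

**Counting turnovers.** The turnover count (the usual turnover number) is the substrate of one hand lost per catalyst charged. Each hand starts at half the percent scale, so the spring run gives 1.94 for the left hand and 0.960 for the right. As a reading, the selectivity factor of the spring run, left hand over right, is about 2.02. The dusk run, at the flask's precatalyst, gives 2.08 for the left hand.

**My reckoning.** I multiply the spring counts by the flask's 2.5 mM, which leaves 45.1 mM of left-handed substrate and 47.6 mM of right-handed. The excess is therefore 2.64%, far below 99%. This takes a subtraction and a division, with no rate constant.

**The forecast.** It says no and 2.6%, arguing that “The plateau scales with catalyst and ignores partner”.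

**The result.** The flask gives no and 2.68%, and at 2.00 h it holds right-handed product at 2.61%, which that number does not show.

    partner + free catalyst + left-handed substrate → free catalyst + left-handed product (k = 12.0 /M²/s)
    partner + free catalyst + right-handed substrate → free catalyst + right-handed product (k = 6.00 /M²/s)
    partner → decomposed reagent (k = 4.80 × 10⁻⁴ /s)
    precatalyst → free catalyst (k = 0.00430 /s)
    partner + free catalyst → spent catalyst (k = 0.280 /M/s)

The neighbouring flask is the same flask with 0.010 M of precatalyst. The same counts leave 30.6 mM of left-handed substrate and 40.4 mM of right-handed, an excess of 13.8%. The neighbouring flask reaches 10.7%, less than that, with left-handed product at 17.4% and right-handed product at 9.64% by 2.00 h. Per catalyst charged, the neighbouring flask made 1.74 of left-handed product and 0.964 of right-handed product.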